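## Retrosynthetic overview

1. The triene side chain is cut at its trisubstituted C=C (Horner–Wittig): a bicyclic C14 methyl ketone plus a C6 dienyl phosphine oxide made separately in four steps.
2. The C5 tertiary alcohol / C4 exocyclic methylene pair comes from reductive opening of a 4α,5α-epoxy-15-iodide, itself from Sharpless epoxidation of a Δ4-15-ol, which comes from a Δ4-4-carbaldehyde.
3. Key step: that enal is closed by an intramolecular (enolexo) aldol condensation, C4 (α to the C15 aldehyde) onto the C5 ring ketone.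
4. The keto aldehyde comes from double ozonolysis. C1–Br is set by SN2 inversion of an aldol carbinol; C10–C1 and the C10 quaternary centre come from a reductive aldol of (S)-carvone with hex-5-enal.
5. Ring order: ring B is carried in from carvone, ring A is closed by the aldol condensation. Decalin locants used below: C1 (Br), C4 (=CH2, C15), C5 (OH), C7 (side chain), C10 (Me); β = face of the C10 methyl.

Assumption: hex-5-enal is bought as such.

## Route

Step 1
Reactants: 1 (S)-(+)-carvone; 2 hex-5-enal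
Product: 4 (2S,5S)-2-[(1S)-1-hydroxyhex-5-en-1-yl]-2-methyl-5-(prop-1-en-2-yl)cyclohexan-1-one, via lithium enolate 3 (not isolated)
Conditions: Li[HB(s-Bu)3] (1.05 equiv), THF, −78 °C; then 2, −78 °C
Reagents that add atoms: none
Why: Conjugate hydride reduction gives only the tetrasubstituted enolate, which undergoes a reductive aldol by axial attack cis to the equatorial isopropenyl group (sets C10) through a closed Zimmerman–Traxler transition state with the aldehyde chain equatorial, placing the C10 methyl and the new C1 hydroxyl syn (C1 S).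

Step 2
Reactants: 4 aldol adduct
Product: 6 (2R,5S)-2-[(1R)-1-bromohex-5-en-1-yl]-2-methyl-5-(prop-1-en-2-yl)cyclohexan-1-one, via triflate 5 (not isolated)
Conditions: Tf2O, pyridine, CH2Cl2, −78 → −30 °C; then n-Bu4NBr (3 equiv), toluene, −30 °C → rt
Reagents that add atoms: tetrabutylammonium bromide, CCCC[N+](CCCC)(CCCC)CCCC.[Br-]
Why: SN2 displacement of the secondary triflate by bromide inverts C1 (S → R, the future 1β-Br); C10 has no hydrogen, so elimination toward the ketone is impossible, and the β-carbonyl disfavours ionisation.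

Step 3
Reactants: 6 bromo ketone
Product: 10 (4R,4aR,7R)-7-acetyl-4-bromo-4a-methyl-2,3,4,4a,5,6,7,8-octahydronaphthalene-1-carbaldehyde, via keto aldehyde 7 (not isolated), via aldol adduct 8 (not isolated), via axial-acetyl enal 9 (not isolated)
Conditions: O3, CH2Cl2, −78 °C; PPh3, −78 °C → rt; then pyrrolidine (0.3 equiv), AcOH (0.3 equiv), 40 °C; then DBU (0.5 equiv), rt
Reagents that add atoms: ozone, [O-][O+]=O
Why: Ozonolysis unmasks the C15 aldehyde and the C7 acetyl together, and the aldehyde enamine then closes ring A onto the C5 ketone by a 6-exo intramolecular aldol condensation, the only closure that can dehydrate to a conjugated enal; the acetyl-bearing C7 equilibrates by enolisation to the equatorial 7β epimer (estimated about 4:1, minor epimer 9 separated and re-equilibrated).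

Step 4
Reactants: 10 enal
Product: 11 1-[(2R,4aR,5R)-5-bromo-8-(hydroxymethyl)-4a-methyl-1,2,3,4,4a,5,6,7-octahydronaphthalen-2-yl]ethan-1-one
Conditions: LiAlH(Ot-Bu)3 (1.1 equiv), THF, −78 → −40 °C
Reagents that add atoms: none
Why: Chemoselective 1,2-hydride reduction of the aldehyde in the presence of the less electrophilic methyl ketone; no stereocentre is formed.

Step 5
Reactants: 11 allylic alcohol
Product: 12 1-[(2R,4aR,5R,8S,8aS)-5-bromo-8,8a-epoxy-8-(hydroxymethyl)-4a-methyldecahydronaphthalen-2-yl]ethan-1-one (the 4α,5α-epoxide)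
Conditions: Ti(Oi-Pr)4 (0.3 equiv), L-(+)-diisopropyl tartrate (0.36 equiv), t-BuOOH (2 equiv), 4 Å molecular sieves, CH2Cl2, −20 °C
Reagents that add atoms: tert-butyl hydroperoxide, CC(C)(C)OO
Why: Sharpless asymmetric epoxidation of the primary allylic alcohol; the L-(+)-tartrate catalyst delivers oxygen to the α-face, which is also the face away from the axial C10 methyl (matched case), fixing the future C5–O configuration.

Step 6
Reactants: 12 epoxy alcohol
Product: 14 1-[(2R,4aR,5R,8aR)-5-bromo-8a-hydroxy-4a-methyl-8-methylidenedecahydronaphthalen-2-yl]ethan-1-one, via epoxy iodide 13 (not isolated)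
Conditions: PPh3, I2, imidazole, THF, 0 °C; then Zn dust, AcOH, 0 °C → rt
Reagents that add atoms: none
Why: Appel-type iodination of the primary alcohol followed by zinc-mediated reductive elimination of the β-iodo epoxide gives the transposed tertiary allylic alcohol regiospecifically; the C5–O bond is untouched, so 5α-OH is retained and the C4 exocyclic methylene is formed.

Step 7
Reactants: 15 methacrolein; 16 triethyl phosphonoacetate
Product: 18 ethyl (2E)-4-methylpenta-2,4-dienoate, via sodium phosphonate carbanion 17 (not isolated)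
Conditions: NaH, THF, 0 °C; then 15, 0 °C → rt
Reagents that add atoms: none
Why: Horner–Wadsworth–Emmons olefination of an aldehyde with a stabilised phosphonate gives the E-enoate.

Step 8
Reactants: 18 dienoate
Product: 19 (2E)-4-methylpenta-2,4-dien-1-ol
Conditions: i-Bu2AlH (2.2 equiv), CH2Cl2, −78 °C
Reagents that add atoms: none
Why: 1,2-Reduction of the conjugated ester to the allylic alcohol without touching the diene.

Step 9
Reactants: 19 dienol
Product: 20 (2E)-1-bromo-4-methylpenta-2,4-diene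
Conditions: PBr3 (0.4 equiv), Et2O, 0 °C
Reagents that add atoms: phosphorus tribromide, BrP(Br)Br
Why: Substitution of the primary allylic alcohol by bromide; the conjugated primary bromide is the stable regioisomer and the E geometry is kept.

Step 10
Reactants: 20 dienyl bromide
Product: 21 [(2E)-4-methylpenta-2,4-dien-1-yl](diphenyl)phosphine oxide
Conditions: Ph2POEt, toluene, 60 °C
Reagents that add atoms: ethyl diphenylphosphinite, CCOP(c1ccccc1)c1ccccc1
Why: Michaelis–Arbuzov reaction at the unhindered primary allylic carbon gives the unrearranged phosphine oxide.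

Step 11
Reactants: 14 hydroxy ketone; 21 dienyl phosphine oxide
Product: 23 (4R,4aR,7R,8aR)-4-bromo-4a-methyl-1-methylidene-7-[(2E,4E)-6-methylhepta-2,4,6-trien-2-yl]decahydronaphthalen-8a-ol (CNP0385268.1), via lithiated phosphine oxide 22 (not isolated)
Conditions: 21 (2.5 equiv), n-BuLi (2.4 equiv), THF, −78 °C; then 14, −78 → 0 °C
Reagents that add atoms: none
Why: Horner–Wittig (Lythgoe-type) olefination of the methyl ketone by the α-carbon of the dienyl phosphine oxide anion (the excess anion covers the free hydroxyl); the bulky decalin is expected to end up trans to the dienyl chain (E), the 4E geometry comes unchanged from 21, and C7 is already the thermodynamic equatorial epimer.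

## Compound list

1 | (S)-(+)-carvone, (5S)-2-methyl-5-(prop-1-en-2-yl)cyclohex-2-en-1-one | CC1=CC[C@@H](CC1=O)C(C)=C | starting material
2 | hex-5-enal | C=CCCCC=O | starting material
3 | lithium (5S)-2-methyl-5-(prop-1-en-2-yl)cyclohex-1-en-1-olate | CC1=C([O-])C[C@H](CC1)C(C)=C.[Li+] | intermediate
4 | (2S,5S)-2-[(1S)-1-hydroxyhex-5-en-1-yl]-2-methyl-5-(prop-1-en-2-yl)cyclohexan-1-one | C=C(C)[C@H]1CC[C@@](C)([C@@H](O)CCCC=C)C(=O)C1 | intermediate
5 | trifluoromethanesulfonate of 4 (same configuration) | C=C(C)[C@H]1CC[C@@](C)([C@@H](OS(=O)(=O)C(F)(F)F)CCCC=C)C(=O)C1 | intermediate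
6 | (2R,5S)-2-[(1R)-1-bromohex-5-en-1-yl]-2-methyl-5-(prop-1-en-2-yl)cyclohexan-1-one | C=C(C)[C@H]1CC[C@@](C)([C@H](Br)CCCC=C)C(=O)C1 | intermediate
7 | (5R)-5-[(1R,4S)-4-acetyl-1-methyl-2-oxocyclohexyl]-5-bromopentanal | CC(=O)[C@H]1CC[C@@](C)([C@H](Br)CCCC=O)C(=O)C1 | intermediate
8 | (4R,4aR)-7-acetyl-4-bromo-8a-hydroxy-4a-methyldecahydronaphthalene-1-carbaldehyde (mixture at C1, C7, C8a) | CC(=O)C1CC[C@@]2(C)[C@H](Br)CCC(C=O)C2(O)C1 | intermediate
9 | (4R,4aR,7S)-7-acetyl-4-bromo-4a-methyl-2,3,4,4a,5,6,7,8-octahydronaphthalene-1-carbaldehyde (7α, axial acetyl) | CC(=O)[C@H]1CC[C@@]2(C)[C@H](Br)CCC(C=O)=C2C1 | intermediate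
10 | (4R,4aR,7R)-7-acetyl-4-bromo-4a-methyl-2,3,4,4a,5,6,7,8-octahydronaphthalene-1-carbaldehyde (7β, equatorial acetyl) | CC(=O)[C@@H]1CC[C@@]2(C)[C@H](Br)CCC(C=O)=C2C1 | intermediate
11 | 1-[(2R,4aR,5R)-5-bromo-8-(hydroxymethyl)-4a-methyl-1,2,3,4,4a,5,6,7-octahydronaphthalen-2-yl]ethan-1-one | CC(=O)[C@@H]1CC[C@@]2(C)[C@H](Br)CCC(CO)=C2C1 | intermediate
12 | 1-[(2R,4aR,5R,8S,8aS)-5-bromo-8,8a-epoxy-8-(hydroxymethyl)-4a-methyldecahydronaphthalen-2-yl]ethan-1-one | CC(=O)[C@@H]1CC[C@@]2(C)[C@H](Br)CC[C@@]3(CO)O[C@@]23C1 | intermediate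
13 | iodide of 12 (CH2OH replaced by CH2I, same configuration) | CC(=O)[C@@H]1CC[C@@]2(C)[C@H](Br)CC[C@@]3(CI)O[C@@]23C1 | intermediate
14 | 1-[(2R,4aR,5R,8aR)-5-bromo-8a-hydroxy-4a-methyl-8-methylidenedecahydronaphthalen-2-yl]ethan-1-one | CC(=O)[C@@H]1CC[C@@]2(C)[C@H](Br)CCC(=C)[C@]2(O)C1 | intermediate
15 | methacrolein (2-methylprop-2-enal) | CC(=C)C=O | starting material
16 | triethyl phosphonoacetate | CCOC(=O)CP(=O)(OCC)OCC | starting material
17 | sodium salt of the carbanion of 16 | CCOC(=O)[CH-]P(=O)(OCC)OCC.[Na+] | intermediate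
18 | ethyl (2E)-4-methylpenta-2,4-dienoate | CCOC(=O)/C=C/C(C)=C | intermediate
19 | (2E)-4-methylpenta-2,4-dien-1-ol | OC/C=C/C(C)=C | intermediate
20 | (2E)-1-bromo-4-methylpenta-2,4-diene | BrC/C=C/C(C)=C | intermediate
21 | [(2E)-4-methylpenta-2,4-dien-1-yl](diphenyl)phosphine oxide | O=P(C/C=C/C(C)=C)(c1ccccc1)c1ccccc1 | intermediate
22 | α-lithio derivative of 21 | O=P([CH-]/C=C/C(C)=C)(c1ccccc1)c1ccccc1.[Li+] | intermediate
23 | (4R,4aR,7R,8aR)-4-bromo-4a-methyl-1-methylidene-7-[(2E,4E)-6-methylhepta-2,4,6-trien-2-yl]decahydronaphthalen-8a-ol | C=C(C)/C=C/C=C(\C)[C@@H]1CC[C@@]2(C)[C@H](Br)CCC(=C)[C@]2(O)C1 | target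

## Step count and risks

Total step count: 11. Longest linear sequence: 7 (steps 1–6 and 11); the phosphine oxide branch is 4 steps (7–10) plus the shared step 11.

The three steps most likely to fail:

**Step 2 (SN2 at a neopentylic secondary carbon; elimination or rearrangement of triflate 5 may win).** The fallback moves the displacement onto the rigid bicycle. Compound 4 is silylated (TESOTf, 2,6-lutidine, CH2Cl2, −78 °C) to triethylsilyl ether F1. Ozonolysis and aldol condensation under the conditions of step 3 lead through keto aldehyde F2, aldol adduct F3 and axial-acetyl enal F4 to silyloxy enal F5. HF·pyridine in THF (acidic, to avoid a vinylogous retro-aldol) frees hydroxy enal F6, whose pseudo-axial C1 hydroxyl is triflated (Tf2O, pyridine, −78 °C) to triflate F7. Displacement by n-Bu4NBr, with the electron-poor enal suppressing homoallylic participation, gives the equatorial bromide, and the route is rejoined at 10.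

**Step 3 (the C7 equilibrium at the Δ4 stage is only modestly biased, and the aldol closes onto a hindered ketone).** The fallback uses the axial acetyl instead of removing it. DBU is left out and 9 is isolated and reduced as in step 4 to allylic alcohol F8. KHSO5 (as its triple salt 2KHSO5·KHSO4·K2SO4) with NaHCO3 in MeCN–H2O converts the methyl ketone into dioxirane F9, which passes oxygen intramolecularly to the α-face of C4=C5 to give epoxy alcohol F10. Iodination and zinc opening as in step 6, through epoxy iodide F11, give the 7-epimeric hydroxy ketone F12. Its axial acetyl is now syn-diaxial to the C5 hydroxyl, so K2CO3 in MeOH epimerises it to 14.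

**Step 11 (ketone olefination: enolisation of the methyl ketone and uncertain E/Z at the new trisubstituted alkene).** The fallback builds the triene by two sp2-based stages. Compound 14 is treated with CH2(Bpin)2 and lithium 2,2,6,6-tetramethylpiperidide (THF, −78 °C → rt, boron–Wittig) to give the E-alkenyl boronate F13. Methacrolein 15 is converted by Takai olefination (CrCl2, a divalent chromium salt, with CHI3 in THF) into (E)-1-iodo-3-methylbuta-1,3-diene F14. Suzuki–Miyaura coupling of F13 with F14 (Pd(PPh3)4, a zerovalent palladium catalyst, K3PO4, THF–H2O) gives 23 directly.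

## Further compounds

F1 | step 2 | triethylsilyl ether of 4 | C=C(C)[C@H]1CC[C@@](C)([C@@H](O[Si](CC)(CC)CC)CCCC=C)C(=O)C1
F2 | step 2 | (5S)-5-[(1S,4S)-4-acetyl-1-methyl-2-oxocyclohexyl]-5-(triethylsilyloxy)pentanal | CC(=O)[C@H]1CC[C@@](C)([C@@H](O[Si](CC)(CC)CC)CCCC=O)C(=O)C1
F3 | step 2 | 7-acetyl-8a-hydroxy-4a-methyl-4-(triethylsilyloxy)decahydronaphthalene-1-carbaldehyde (mixture at C1, C7, C8a) | CC(=O)C1CC[C@@]2(C)[C@@H](O[Si](CC)(CC)CC)CCC(C=O)C2(O)C1
F4 | step 2 | 7α-acetyl-1α-(triethylsilyloxy) Δ4-enal | CC(=O)[C@H]1CC[C@@]2(C)[C@@H](O[Si](CC)(CC)CC)CCC(C=O)=C2C1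
F5 | step 2 | 7β-acetyl-1α-(triethylsilyloxy) Δ4-enal | CC(=O)[C@@H]1CC[C@@]2(C)[C@@H](O[Si](CC)(CC)CC)CCC(C=O)=C2C1
F6 | step 2 | 7β-acetyl-1α-hydroxy Δ4-enal | CC(=O)[C@@H]1CC[C@@]2(C)[C@@H](O)CCC(C=O)=C2C1
F7 | step 2 | 1α-triflate of F6 | CC(=O)[C@@H]1CC[C@@]2(C)[C@@H](OS(=O)(=O)C(F)(F)F)CCC(C=O)=C2C1
F8 | step 3 | 7α-acetyl epimer of 11 | CC(=O)[C@H]1CC[C@@]2(C)[C@H](Br)CCC(CO)=C2C1
F9 | step 3 | dioxirane formed from the acetyl group of F8 | CC1(OO1)[C@H]2CC[C@@]3(C)[C@H](Br)CCC(CO)=C3C2
F10 | step 3 | 7α-acetyl epimer of 12 | CC(=O)[C@H]1CC[C@@]2(C)[C@H](Br)CC[C@@]3(CO)O[C@@]23C1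
F11 | step 3 | 7α-acetyl epimer of 13 | CC(=O)[C@H]1CC[C@@]2(C)[C@H](Br)CC[C@@]3(CI)O[C@@]23C1
F12 | step 3 | 7α-acetyl epimer of 14 | CC(=O)[C@H]1CC[C@@]2(C)[C@H](Br)CCC(=C)[C@]2(O)C1
F13 | step 11 | (E)-alkenyl pinacol boronate from 14 | CC1(C)OB(/C=C(\C)[C@@H]2CC[C@@]3(C)[C@H](Br)CCC(=C)[C@]3(O)C2)OC1(C)C
F14 | step 11 | (E)-1-iodo-3-methylbuta-1,3-diene | I/C=C/C(C)=C
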